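**Retrosynthetic overview**
1. Sclerotiorin ⇒ its 7-alcohol (acetylation last).
2. The 7-alcohol ⇒ an acyclic chloro-enynone hung on a lactate-derived dioxolanone. Both rings close in one flask: ring A (carbocycle) first, by vinylogous Dieckmann closure C8a→C8 onto the acylal lactone; then ring B (pyran), by C1 insertion at C8a and 6-endo oxa-cyclisation onto the alkyne.
3. Chloro-enynone ⇒ Sonogashira union (C4–C4a) of a chiral dienyne with the enol triflate of a 2-chloro-1,3-diketone.
4. Chloro-diketone ⇒ pivalaldehyde acetal of (R)-lactic acid + diketene + NCS. C7 is set here by self-regeneration of the lactate stereocentre, so no oxidative dearomatisation is needed.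
5. Dienyne ⇒ (S)-2-methylbutan-1-ol by oxidation, Wittig and Horner–Wadsworth–Emmons olefinations.

Assumption: (R)-lactic acid (D-lactic acid, the fermentation monomer of poly(D-lactide)) and stabilised diketene are counted as cheap commercial materials; the tetrasubstituted chloroalkenes are drawn without geometry because that geometry is erased in the ring-forming step.

**Route**

Step 1
Reactants: 1 (S)-2-methylbutan-1-ol
Product: 2 (S)-2-methylbutanal
Conditions: TEMPO (1 mol %), KBr (10 mol %), NaOCl, NaHCO3, CH2Cl2/H2O, 0 °C; used as a CH2Cl2 solution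
Reagents that add atoms: none
Why: Anelli (TEMPO/hypochlorite) oxidation in a buffered two-phase system stops at the aldehyde at 0 °C without epimerising the α-stereocentre; no new stereocentre.

Step 2
Reactants: 2 (S)-2-methylbutanal; 3 2-(triphenylphosphoranylidene)propanal
Product: 4 (S,E)-2,4-dimethylhex-2-enal
Conditions: PhMe, 80 °C
Reagents that add atoms: none
Why: Wittig olefination with the stabilised formyl ylide gives the (E)-trisubstituted enal under neutral conditions, so the adjacent stereocentre is untouched.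

Step 3
Reactants: 4 (S,E)-2,4-dimethylhex-2-enal; 5 diethyl [3-(trimethylsilyl)prop-2-yn-1-yl]phosphonate
Product: 7 (S,3E,5E)-5,7-dimethylnona-3,5-dien-1-yne, via silyl dienyne 6 (not isolated)
Conditions: LiN(SiMe3)2, THF, −78 to 0 °C; then K2CO3 (0.2 equiv), MeOH, 23 °C
Reagents that add atoms: none
Why: Horner–Wadsworth–Emmons olefination of the enal with the lithiated propargyl phosphonate is E-selective, and methanolysis then removes the silyl group in the same flask; no stereocentre is touched.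

Step 4
Reactants: 8 (R)-lactic acid; 9 pivalaldehyde
Product: 10 (2R,5R)-2-tert-butyl-5-methyl-1,3-dioxolan-4-one
Conditions: TsOH·H2O (cat.), H2SO4 (cat.), pentane, reflux, Dean–Stark; recrystallisation from pentane/Et2O at −78 °C
Reagents that add atoms: none
Why: Seebach acetalisation (first stage of self-regeneration of stereocentres) keeps the lactate centre (R) and sets the acetal centre (2R) through the thermodynamic cis preference, the cis isomer being purified by crystallisation.

Step 5
Reactants: 10 (2R,5R)-2-tert-butyl-5-methyl-1,3-dioxolan-4-one; 11 diketene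
Product: 13 (2R,5S)-2-tert-butyl-5-(2-chloro-3-oxobutanoyl)-5-methyl-1,3-dioxolan-4-one, via diketone 12 (not isolated)
Conditions: LiN(iPr)2, THF, −78 °C; diketene, −78 °C; then NCS, −78 to 0 °C
Reagents that add atoms: N-chlorosuccinimide, O=C1CCC(=O)N1Cl
Why: Seebach enolate C-acylation: diketene acetoacetylates the planar lithium enolate on the face anti to tert-butyl, which sets the quaternary centre (5S, the future C7 with R configuration) with overall retention, and the resulting lithium 1,3-diketonate is chlorinated at its central carbon by NCS (electrophilic α-chlorination).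

Step 6
Reactants: 13 (2R,5S)-2-tert-butyl-5-(2-chloro-3-oxobutanoyl)-5-methyl-1,3-dioxolan-4-one
Product: 14 (2R,5S)-2-tert-butyl-5-[2-chloro-3-(trifluoromethanesulfonyloxy)but-2-enoyl]-5-methyl-1,3-dioxolan-4-one
Conditions: Tf2O, iPr2NEt, CH2Cl2, −78 °C
Reagents that add atoms: triflic anhydride, O=S(=O)(OS(=O)(=O)C(F)(F)F)C(F)(F)F
Why: Enol triflate formation: the 2-chloro-1,3-diketone enolises readily and is O-sulfonylated at the unhindered acetyl oxygen rather than at the oxygen next to the quaternary carbon; the quaternary centre cannot enolise.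

Step 7
Reactants: 14 (2R,5S)-2-tert-butyl-5-[2-chloro-3-(trifluoromethanesulfonyloxy)but-2-enoyl]-5-methyl-1,3-dioxolan-4-one; 7 (S,3E,5E)-5,7-dimethylnona-3,5-dien-1-yne
Product: 15 (2R,5S)-2-tert-butyl-5-[(6E,8E,10S)-2-chloro-3,8,10-trimethyldodeca-2,6,8-trien-4-ynoyl]-5-methyl-1,3-dioxolan-4-one
Conditions: PdCl2(PPh3)2 (5 mol %), CuI (10 mol %), Et3N, THF, 23 °C
Reagents that add atoms: none
Why: Sonogashira coupling: the vinylogous acyl triflate adds oxidatively to zerovalent palladium at room temperature far faster than the α-chloride, and a tertiary amine does not open the acylal lactone; no stereocentre is touched.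

Step 8
Reactants: 15 (2R,5S)-2-tert-butyl-5-[(6E,8E,10S)-2-chloro-3,8,10-trimethyldodeca-2,6,8-trien-4-ynoyl]-5-methyl-1,3-dioxolan-4-one
Product: 19 7-deacetylsclerotiorin, via cyclohexenedione 16 (not isolated), via enaminone 17 (not isolated), via hydroxymethylene dione 18 (not isolated)
Conditions: LiN(SiMe3)2 (2.2 equiv), THF, −78 to 0 °C; AcOH (2.2 equiv), then Me2NCH(OMe)2, 23 °C; 1 M aq. HCl, 23 °C; then KH2PO4/K2HPO4 buffer (pH 7), CuI (10 mol %), MeCN, 23 °C
Reagents that add atoms: N,N-dimethylformamide dimethyl acetal, COC(OC)N(C)C; water, O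
Why: Proposed new method: γ-deprotonation of the β-methyl enone gives a cross-conjugated dienolate whose C4a–C5 bond rotates freely (so either alkene isomer of 15 converges), and its γ-carbon acylates the activated acylal lactone in a six-membered vinylogous Dieckmann closure that expels pivalaldehyde and forms ring A as a vinylogous acid in which the chlorine keeps C5 and C8a distinct, so the lactate-derived quaternary carbon stays stereodefined (no new stereocentre); the only CH2 of this 1,3-dione analogue then condenses with the amide acetal, acid hydrolysis unmasks the formyl enol, and monovalent copper catalyses 6-endo-dig oxa-cyclisation onto the conjugated alkyne to close ring B; closest known reactions are vinylogous Dieckmann cyclisations of dienolates, aminomethylenation of cyclohexane-1,3-diones, and copper-catalysed cycloisomerisation of formyl vinylogous acids to azaphilones.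

Step 9
Reactants: 19 7-deacetylsclerotiorin
Product: 20 sclerotiorin
Conditions: Ac2O, DMAP (0.2 equiv), CH2Cl2, 23 °C
Reagents that add atoms: acetic anhydride, CC(=O)OC(C)=O
Why: DMAP-catalysed acylation of the tertiary alcohol, a known transformation of 7-hydroxy azaphilones; no stereocentre is touched.

**Compound list**
1 | (S)-2-methylbutan-1-ol | CC[C@H](C)CO | starting material
2 | (S)-2-methylbutanal | CC[C@H](C)C=O | intermediate
3 | 2-(triphenylphosphoranylidene)propanal | CC(C=O)=P(c1ccccc1)(c1ccccc1)c1ccccc1 | starting material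
4 | (S,E)-2,4-dimethylhex-2-enal | CC[C@H](C)/C=C(C)/C=O | intermediate
5 | diethyl [3-(trimethylsilyl)prop-2-yn-1-yl]phosphonate | CCOP(=O)(CC#C[Si](C)(C)C)OCC | starting material
6 | trimethyl[(S,3E,5E)-5,7-dimethylnona-3,5-dien-1-yn-1-yl]silane | CC[C@H](C)/C=C(C)/C=C/C#C[Si](C)(C)C | intermediate
7 | (S,3E,5E)-5,7-dimethylnona-3,5-dien-1-yne | CC[C@H](C)/C=C(C)/C=C/C#C | intermediate
8 | (R)-lactic acid | C[C@@H](O)C(=O)O | starting material
9 | pivalaldehyde | CC(C)(C)C=O | starting material
10 | (2R,5R)-2-tert-butyl-5-methyl-1,3-dioxolan-4-one (cis) | C[C@H]1O[C@@H](C(C)(C)C)OC1=O | intermediate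
11 | diketene (4-methyleneoxetan-2-one) | C=C1CC(=O)O1 | starting material
12 | (2R,5S)-2-tert-butyl-5-methyl-5-(3-oxobutanoyl)-1,3-dioxolan-4-one | C[C@@]1(C(=O)CC(C)=O)O[C@@H](C(C)(C)C)OC1=O | intermediate
13 | (2R,5S)-2-tert-butyl-5-(2-chloro-3-oxobutanoyl)-5-methyl-1,3-dioxolan-4-one (epimers at CHCl) | C[C@@]1(C(=O)C(Cl)C(C)=O)O[C@@H](C(C)(C)C)OC1=O | intermediate
14 | (2R,5S)-2-tert-butyl-5-[2-chloro-3-(trifluoromethanesulfonyloxy)but-2-enoyl]-5-methyl-1,3-dioxolan-4-one (E/Z mixture) | C[C@@]1(C(=O)C(Cl)=C(C)OS(=O)(=O)C(F)(F)F)O[C@@H](C(C)(C)C)OC1=O | intermediate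
15 | (2R,5S)-2-tert-butyl-5-[(6E,8E,10S)-2-chloro-3,8,10-trimethyldodeca-2,6,8-trien-4-ynoyl]-5-methyl-1,3-dioxolan-4-one (2E/2Z mixture) | C[C@@]1(C(=O)C(Cl)=C(C)C#C/C=C/C(C)=C/[C@@H](C)CC)O[C@@H](C(C)(C)C)OC1=O | intermediate
16 | (R)-4-chloro-5-[(S,3E,5E)-5,7-dimethylnona-3,5-dien-1-yn-1-yl]-2-hydroxy-2-methylcyclohex-4-ene-1,3-dione | CC[C@H](C)/C=C(C)/C=C/C#CC1=C(Cl)C(=O)[C@](C)(O)C(=O)C1 | intermediate
17 | (R)-4-chloro-6-[(dimethylamino)methylidene]-5-[(S,3E,5E)-5,7-dimethylnona-3,5-dien-1-yn-1-yl]-2-hydroxy-2-methylcyclohex-4-ene-1,3-dione | CC[C@H](C)/C=C(C)/C=C/C#CC1=C(Cl)C(=O)[C@](C)(O)C(=O)C1=CN(C)C | intermediate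
18 | (R)-4-chloro-5-[(S,3E,5E)-5,7-dimethylnona-3,5-dien-1-yn-1-yl]-2-hydroxy-6-(hydroxymethylidene)-2-methylcyclohex-4-ene-1,3-dione | CC[C@H](C)/C=C(C)/C=C/C#CC1=C(Cl)C(=O)[C@](C)(O)C(=O)C1=CO | intermediate
19 | 7-deacetylsclerotiorin, (R)-5-chloro-3-[(S,1E,3E)-3,5-dimethylhepta-1,3-dien-1-yl]-7-hydroxy-7-methyl-6H-isochromene-6,8(7H)-dione | CC[C@H](C)/C=C(C)/C=C/C1=CC2=C(Cl)C(=O)[C@](C)(O)C(=O)C2=CO1 | intermediate
20 | sclerotiorin, (R)-5-chloro-3-[(S,1E,3E)-3,5-dimethylhepta-1,3-dien-1-yl]-7-methyl-6,8-dioxo-7,8-dihydro-6H-isochromen-7-yl acetate | CC[C@H](C)/C=C(C)/C=C/C1=CC2=C(Cl)C(=O)[C@](C)(OC(C)=O)C(=O)C2=CO1 | target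

**Step count**
Total steps: 9. Longest linear sequence: 6 (steps 4, 5, 6, 7, 8, 9 from (R)-lactic acid; the side-chain branch 1, 2, 3, 7, 8, 9 is equally long).

**Steps most likely to fail, with fallbacks**

Step 8 (ring closure may stall through dienolate geometry, chloride loss or α-ketol rearrangement of the dianion). The fallback sets out from 15 and installs C1 before any ring is closed. Condensation of the γ-methyl group with tBuOCH(NMe2)2 in PhMe gives the push-pull dienamine (2R,5S)-2-tert-butyl-5-[(6E,8E,10S)-2-chloro-3-[2-(dimethylamino)ethenyl]-8,10-dimethyldodeca-2,6,8-trien-4-ynoyl]-5-methyl-1,3-dioxolan-4-one F7. Its enamine β-carbon then acylates the acylal lactone under neutral conditions (PhMe, 80–110 °C, MgBr2·OEt2) with loss of pivalaldehyde. The route is rejoined at 17, which is hydrolysed and cyclised as in the last stages of step 8.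

Step 5 (diketene may O-acylate or oligomerise, or the diketonate may over-chlorinate). The fallback sets out from 10. Its lithium enolate is acylated with but-2-ynoyl chloride to the ynone (2R,5S)-5-(but-2-ynoyl)-2-tert-butyl-5-methyl-1,3-dioxolan-4-one F1. Anti addition of chlorine with PhICl2 in CH2Cl2 gives (2R,5S)-2-tert-butyl-5-[(E)-2,3-dichlorobut-2-enoyl]-5-methyl-1,3-dioxolan-4-one F2. Sonogashira coupling of 7 at the β-chloride only (a vinylogous acid chloride; PdCl2(PPh3)2, CuI, Et3N) comes back to the route at 15, bypassing 13 and 14.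

Step 6 (triflation may occur at the wrong enol oxygen). The fallback sets out from 7 and 10 and builds the chloro-enyne acyl unit separately, from a β-keto ester that has only one ketone oxygen. Commercial ethyl 2-chloroacetoacetate is triflated (Tf2O, iPr2NEt) to ethyl 2-chloro-3-(trifluoromethanesulfonyloxy)but-2-enoate F3. Sonogashira coupling with 7 gives ethyl (6E,8E,10S)-2-chloro-3,8,10-trimethyldodeca-2,6,8-trien-4-ynoate F4. Saponification with LiOH gives (6E,8E,10S)-2-chloro-3,8,10-trimethyldodeca-2,6,8-trien-4-ynoic acid F5, and (COCl)2 with catalytic DMF gives (6E,8E,10S)-2-chloro-3,8,10-trimethyldodeca-2,6,8-trien-4-ynoyl chloride F6. C-acylation of the lithium enolate of 10 (LiN(iPr)2, THF, −78 °C) with F6, anti to tert-butyl, returns to the route at 15.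

**Further compounds**
F1 | step 5 | (2R,5S)-5-(but-2-ynoyl)-2-tert-butyl-5-methyl-1,3-dioxolan-4-one | C[C@@]1(C(=O)C#CC)O[C@@H](C(C)(C)C)OC1=O
F2 | step 5 | (2R,5S)-2-tert-butyl-5-[(E)-2,3-dichlorobut-2-enoyl]-5-methyl-1,3-dioxolan-4-one | C[C@@]1(C(=O)/C(Cl)=C(/C)Cl)O[C@@H](C(C)(C)C)OC1=O
F3 | step 6 | ethyl 2-chloro-3-(trifluoromethanesulfonyloxy)but-2-enoate (E/Z mixture) | CCOC(=O)C(Cl)=C(C)OS(=O)(=O)C(F)(F)F
F4 | step 6 | ethyl (6E,8E,10S)-2-chloro-3,8,10-trimethyldodeca-2,6,8-trien-4-ynoate (2E/2Z mixture) | CCOC(=O)C(Cl)=C(C)C#C/C=C/C(C)=C/[C@@H](C)CC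
F5 | step 6 | (6E,8E,10S)-2-chloro-3,8,10-trimethyldodeca-2,6,8-trien-4-ynoic acid (2E/2Z mixture) | OC(=O)C(Cl)=C(C)C#C/C=C/C(C)=C/[C@@H](C)CC
F6 | step 6 | (6E,8E,10S)-2-chloro-3,8,10-trimethyldodeca-2,6,8-trien-4-ynoyl chloride (2E/2Z mixture) | ClC(=O)C(Cl)=C(C)C#C/C=C/C(C)=C/[C@@H](C)CC
F7 | step 8 | (2R,5S)-2-tert-butyl-5-[(6E,8E,10S)-2-chloro-3-[2-(dimethylamino)ethenyl]-8,10-dimethyldodeca-2,6,8-trien-4-ynoyl]-5-methyl-1,3-dioxolan-4-one | C[C@@]1(C(=O)C(Cl)=C(C=CN(C)C)C#C/C=C/C(C)=C/[C@@H](C)CC)O[C@@H](C(C)(C)C)OC1=O
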